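**Retrosynthetic overview**

1. The pyranone is made last, by cutting O1′–C6′ and C4′–C5′ in one Pd(0) allene heteroannulation: target ⇒ allenyl ketone (ring–CO–CH=C=CMe2) + (Z)-3-iodoacrylic acid. The enabling feature is that the ring oxygen sits on the gem-dimethyl carbon C6′, which is allylic to the exocyclic enone C5′=C6–C7(=O), while C5′ also carries the cis C4′=C3′–CO2 arm. This O–CMe2–C(vinyl)=CH–acyl array is a carboxylate-trapped 2-vinyl-π-allyl whose central carbon C5′ was an allene sp carbon.
2. Allenyl ketone ⇒ 14,15-epoxy δ-lactone (a temporary C17–O–C16 tether holds the ester carbon cis to C13; nucleophilic epoxidation; lactone then opened and C17 oxidised) ⇒ C17 bromoacetate of a β-hydroxy ketone (Sm-Reformatsky, dehydration).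
3. β-Hydroxy ketone ⇒ cyclohexanone + 4-methylpenta-2,3-dienal (aldol sets quaternary C8) ⇒ (S)-carvone + furan-3-carbaldehyde (reductive aldol sets quaternary C13).
4. Chiral pool map: carvone C1/C2/C3/C4/C5/C6 = C14/C13/C12/C11/C9/C8; the carvone methyl is the C13 methyl; isopropenyl becomes the (R)-CH(OH)CH3 group.
5. Ring order: cyclohexane (from carvone) → temporary δ-lactone → spiro-oxirane → lactone opened → pyranone.

Key step: step 17

**Remarks**

- Locants (limonoid numbering): cyclohexane C8 (CH3, acyl), C9 (hydroxyethyl), C11, C12, C13 (CH3, furoyl), C14 (spiro-epoxide). C15/C16 = epoxide CH/ester carbon; C17 = furyl-bearing carbon; C10 = carbinol carbon; C7 = side-chain ketone; C6 = enone CH. Pyranone: O1′, C2′(=O), C3′=C4′, C5′ (ylidene), C6′ (CMe2).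
- SMILES show the expected major epimer at the transient centres (C17 carbinol, C8–H in 7–10, C7 carbinol, C14 carbinol in 19); each is erased later.
- Assumption: (Z)-3-iodoacrylic acid and 3-methylbuta-1,2-diene are purchased.

**Route**

Step 1
Reactants: 1 (S)-(+)-carvone; 2 furan-3-carbaldehyde
Product: 4 aldol adduct (2S,5S)-2-[(S)-furan-3-yl(hydroxy)methyl]-2-methyl-5-(prop-1-en-2-yl)cyclohexan-1-one, via lithium enolate 3 (not isolated)
Conditions: L-Selectride, THF, −78 °C; then 2, −78 °C; H2O
Reagents that add atoms: none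
Why: Conjugate hydride reduction gives the regiodefined enolate, and its aldol addition (reductive aldol, Zimmerman–Traxler) should occur by axial attack cis to the isopropenyl group, as in Robinson annulations of dihydrocarvone, setting quaternary C13 with its methyl trans to isopropenyl; the carbinol centre is oxidised away in step 14.

Step 2
Reactants: 4 aldol adduct
Product: 5 C17 O-triethylsilyl ether of 4
Conditions: TESOTf, 2,6-lutidine, CH2Cl2, −78 °C
Reagents that add atoms: triethylsilyl triflate CC[Si](CC)(CC)OS(=O)(=O)C(F)(F)F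
Why: Silyl triflate protection of the hindered secondary alcohol blocks retro-aldol and leaves C8 as the only enolisable position.

Step 3
Reactants: 5 TES ether
Product: 7 C8-methyl ketone (8-CH3 trans to the C9 isopropenyl), via lithium C8-enolate 6 (not isolated)
Conditions: LDA, THF, −78 °C; MeI, −78 → −20 °C
Reagents that add atoms: iodomethane CI
Why: Kinetic enolate alkylation at the only α-CH2 (C8); the configuration of this centre is erased by enolisation in step 8.

Step 4
Reactants: 7 C8-methyl ketone
Product: 8 C10 methyl ketone (isopropenyl cleaved to acetyl)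
Conditions: OsO4 (cat.), NaIO4, 2,6-lutidine, dioxane/H2O, rt
Reagents that add atoms: sodium periodate [Na+].[O-]I(=O)(=O)=O (oxygen source, relayed by catalytic osmium tetroxide O=[Os](=O)(=O)=O)
Why: Lemieux–Johnson oxidative cleavage, in which the 1,1-disubstituted alkene should be dihydroxylated much faster than the furan.

Step 5
Reactants: 8 C10 methyl ketone
Product: 9 (10R)-alcohol
Conditions: (S)-Me-CBS (cat.), BH3·SMe2, THF, −30 °C; MeOH
Reagents that add atoms: none
Why: Corey–Bakshi–Shibata reduction under reagent control (ring carbon large, methyl small) should give the (R)-carbinol, matched with the Felkin–Anh preference, while the C14 ketone (α-quaternary, α′-tertiary) is too hindered to compete.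

Step 6
Reactants: 9 (10R)-alcohol
Product: 10 (10R) O-TBS ether
Conditions: TBSCl, imidazole, DMF, rt
Reagents that add atoms: tert-butyldimethylsilyl chloride CC(C)(C)[Si](C)(C)Cl
Why: Standard silylation of an unhindered secondary alcohol before the second enolate step.

Step 7
Reactants: 11 3-methylbuta-1,2-diene
Product: 13 4-methylpenta-2,3-dienal, via 1-lithio-3-methylbuta-1,2-diene 12 (not isolated)
Conditions: n-BuLi, THF, −78 → −40 °C; DMF, −78 °C; aq. NaH2PO4
Reagents that add atoms: N,N-dimethylformamide CN(C)C=O
Why: Allenic C–H lithiation at the unsubstituted terminus followed by formylation with DMF at the same carbon, the tertiary γ-carbon being too hindered to react.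

Step 8
Reactants: 10 (10R) O-TBS ether; 13 4-methylpenta-2,3-dienal
Product: 16 C7 O-TBS allenyl carbinol ketone (C8 quaternary), via lithium C8-enolate 14 (not isolated), via lithium aldolate 15 (not isolated)
Conditions: LDA, THF, −78 → 0 °C; 13, −78 °C; TBSOTf, −78 → −40 °C
Reagents that add atoms: tert-butyldimethylsilyl triflate CC(C)(C)[Si](C)(C)OS(=O)(=O)C(F)(F)F
Why: Aldol 1,2-addition of the tetrasubstituted enolate to the non-enolisable aldehyde, entering anti to the adjacent C9 substituent (A1,2-strain-controlled axial attack), should place C7 trans and the C8 methyl cis to the C9 side chain; in-situ O-silylation of the aldolate blocks retro-aldol, and the carbinol centre is oxidised away in step 16.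

Step 9
Reactants: 16 C7 O-TBS allenyl carbinol ketone
Product: 17 C17 alcohol (β-hydroxy ketone)
Conditions: HF·pyridine, pyridine, THF, 0 °C
Reagents that add atoms: none
Why: Fluoride-mediated desilylation should cleave the triethylsilyl ether selectively in the presence of the two secondary TBS ethers.

Step 10
Reactants: 17 C17 alcohol
Product: 18 C17 bromoacetate
Conditions: BrCH2COBr, pyridine, DMAP (cat.), CH2Cl2, −20 → 0 °C
Reagents that add atoms: bromoacetyl bromide BrCC(Br)=O
Why: O-Acylation with a reactive acyl bromide under non-enolising conditions, so that retro-aldol is avoided.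

Step 11
Reactants: 18 C17 bromoacetate
Product: 19 β-hydroxy δ-lactone (C15–C14 bond formed)
Conditions: SmI2, THF, −78 → −40 °C
Reagents that add atoms: none
Why: Intramolecular samarium Reformatsky reaction, in which the small chelated samarium enolate should add to the doubly neopentyl C14 ketone in a six-membered closure; the C14 configuration does not matter because it is removed in step 12.

Step 12
Reactants: 19 β-hydroxy δ-lactone
Product: 20 α,β-unsaturated δ-lactone (C14=C15)
Conditions: Burgess reagent, toluene, 60 °C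
Reagents that add atoms: none
Why: Burgess syn-dehydration of the tertiary alcohol can only go towards C15 (the sole β-hydrogens), and the lactone ring forces C16 cis to C13 on the new alkene.

Step 13
Reactants: 20 α,β-unsaturated δ-lactone
Product: 21 14,15-epoxy δ-lactone
Conditions: t-BuOOH, n-BuLi, THF, −78 → 0 °C
Reagents that add atoms: tert-butyl hydroperoxide CC(C)(C)OO
Why: Nucleophilic (Weitz–Scheffer-type) epoxidation with lithium tert-butylperoxide spares furan and allene; the peroxide should add to C14 from the face anti to the C13 methyl and the C8 allenylcarbinol chain (the face of H-17 and the C8 methyl), and closure at C15 inside the lactone fixes both epoxide centres.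

Step 14
Reactants: 21 14,15-epoxy δ-lactone
Product: 24 keto ester (C17 furyl ketone and C16 methyl ester), via lithium hydroxy carboxylate 22 (not isolated), via hydroxy methyl ester 23 (not isolated)
Conditions: LiOH, THF/H2O, 0 °C; MeI, DMF, rt; DMP, NaHCO3, CH2Cl2, 0 °C
Reagents that add atoms: lithium hydroxide [Li+].[OH-]; iodomethane CI
Why: Saponification of the strained trans-fused lactone, O-alkylation of the carboxylate (the glycidic acid is never set free) and immediate Dess–Martin oxidation of the released furyl carbinol, which should make relactonisation impossible.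

Step 15
Reactants: 24 keto ester
Product: 25 diol (C7-OH and C10-OH free)
Conditions: HF·pyridine, pyridine, THF, 0 °C → rt
Reagents that add atoms: none
Why: Buffered fluoride desilylation should remove both TBS ethers under conditions tolerated by the epoxide, the ester and the allene.

Step 16
Reactants: 25 diol
Product: 26 allenyl ketone
Conditions: MnO2, CH2Cl2, rt
Reagents that add atoms: none
Why: Chemoselective MnO2 oxidation of the allenic (allylic-type) carbinol should leave the saturated C10 alcohol untouched.

Step 17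
Reactants: 26 allenyl ketone; 27 (Z)-3-iodoacrylic acid
Product: 29 CNP0293135.1, via σ-allylpalladium iodide 28 (not isolated)
Conditions: Pd(OAc)2 (10 mol%), P(2-furyl)3 (20 mol%), NaHCO3, DMF, 45 °C, slow addition of 26
Reagents that add atoms: none
Why: Oxidative addition of Pd(0) into the C–I bond of 27 (Z geometry retained), carbopalladation of the allene at its central carbon (new C4′–C5′ bond) and attack of the cis-carboxylate on the CMe2 terminus of the acyl-substituted π-allyl (28, drawn in its η1 form) should form the O1′–C6′ bond and release Pd(0); the closest known reaction type is the Larock heteroannulation of 1,2-dienes with vinylic halides bearing a carboxylic acid, together with Pd-catalysed couplings of 1,2-allenyl ketones with organic halides. The pyranone closes in a six-membered mode, 6-endo with respect to the C5′–C6′ allyl bond, which amounts to an SN2′-type displacement of palladium from the carbon α to the ketone. No stereocentre is created; the exocyclic C5′=C6 geometry is set by the syn π-allyl, because an anti acyl group at C6 would clash with the anti methyl on C6′, and π–σ–π equilibration through the C-bound palladium enolate should funnel both allyl isomers to the E enone. The step needs attack at C6′ and not at the acyl-bearing terminus, which would give an isomeric six-membered lactone; this is secured by the ketone directing nucleophiles to the distal terminus, by the preference of these annulations for the more substituted terminus, and by reversible ionisation of the tertiary allylic carboxylate towards the fully conjugated product. The gem-dimethyl terminus also blocks cycloisomerisation of the allenyl ketone to a furan, and the weakly nucleophilic phosphine should avoid phosphine addition to the allenone.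

**Compound list**

1 | (S)-(+)-carvone | CC1=CC[C@@H](CC1=O)C(C)=C | starting material
2 | furan-3-carbaldehyde | O=Cc1ccoc1 | starting material
3 | lithium enolate of (S)-dihydrocarvone | [Li+].[O-]C1=C(C)CC[C@H](C(C)=C)C1 | intermediate
4 | aldol adduct (2S,5S)-2-[(S)-furan-3-yl(hydroxy)methyl]-2-methyl-5-(prop-1-en-2-yl)cyclohexan-1-one | O=C1[C@](C)([C@@H](O)c2ccoc2)CC[C@H](C(C)=C)C1 | intermediate
5 | C17 O-triethylsilyl ether of 4 | O=C1[C@](C)([C@@H](O[Si](CC)(CC)CC)c2ccoc2)CC[C@H](C(C)=C)C1 | intermediate
6 | lithium C8-enolate of 5 | [Li+].[O-]C=1[C@](C)([C@@H](O[Si](CC)(CC)CC)c2ccoc2)CC[C@H](C(C)=C)C=1 | intermediate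
7 | C8-methyl ketone (8-CH3 trans to isopropenyl) | O=C1[C@](C)([C@@H](O[Si](CC)(CC)CC)c2ccoc2)CC[C@H](C(C)=C)[C@H]1C | intermediate
8 | C10 methyl ketone (acetyl at C9) | O=C1[C@](C)([C@@H](O[Si](CC)(CC)CC)c2ccoc2)CC[C@H](C(C)=O)[C@H]1C | intermediate
9 | (10R)-alcohol | O=C1[C@](C)([C@@H](O[Si](CC)(CC)CC)c2ccoc2)CC[C@H]([C@@H](C)O)[C@H]1C | intermediate
10 | (10R) O-TBS ether | O=C1[C@](C)([C@@H](O[Si](CC)(CC)CC)c2ccoc2)CC[C@H]([C@@H](C)O[Si](C)(C)C(C)(C)C)[C@H]1C | intermediate
11 | 3-methylbuta-1,2-diene | CC(C)=C=C | starting material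
12 | 1-lithio-3-methylbuta-1,2-diene | [Li]C=C=C(C)C | intermediate
13 | 4-methylpenta-2,3-dienal | CC(C)=C=CC=O | intermediate
14 | lithium C8-enolate of 10 | [Li+].[O-]C=1[C@](C)([C@@H](O[Si](CC)(CC)CC)c2ccoc2)CC[C@H]([C@@H](C)O[Si](C)(C)C(C)(C)C)C=1C | intermediate
15 | lithium aldolate (C7 alkoxide) | O=C1[C@](C)([C@@H](O[Si](CC)(CC)CC)c2ccoc2)CC[C@H]([C@@H](C)O[Si](C)(C)C(C)(C)C)[C@@]1(C)[C@@H]([O-])C=C=C(C)C.[Li+] | intermediate
16 | C7 O-TBS allenyl carbinol ketone (C8: CH3 cis, C7 trans to the C9 side chain) | O=C1[C@](C)([C@@H](O[Si](CC)(CC)CC)c2ccoc2)CC[C@H]([C@@H](C)O[Si](C)(C)C(C)(C)C)[C@@]1(C)[C@@H](O[Si](C)(C)C(C)(C)C)C=C=C(C)C | intermediate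
17 | C17 alcohol (β-hydroxy ketone) | O=C1[C@](C)([C@@H](O)c2ccoc2)CC[C@H]([C@@H](C)O[Si](C)(C)C(C)(C)C)[C@@]1(C)[C@@H](O[Si](C)(C)C(C)(C)C)C=C=C(C)C | intermediate
18 | C17 bromoacetate | O=C1[C@](C)([C@@H](OC(=O)CBr)c2ccoc2)CC[C@H]([C@@H](C)O[Si](C)(C)C(C)(C)C)[C@@]1(C)[C@@H](O[Si](C)(C)C(C)(C)C)C=C=C(C)C | intermediate
19 | β-hydroxy δ-lactone (C14 tertiary alcohol) | O=C1O[C@@H](c5ccoc5)[C@]2(C)CC[C@H]([C@@H](C)O[Si](C)(C)C(C)(C)C)[C@@](C)([C@@H](O[Si](C)(C)C(C)(C)C)C=C=C(C)C)[C@]2(O)C1 | intermediate
20 | α,β-unsaturated δ-lactone (C14=C15) | O=C1O[C@@H](c5ccoc5)[C@]2(C)CC[C@H]([C@@H](C)O[Si](C)(C)C(C)(C)C)[C@@](C)([C@@H](O[Si](C)(C)C(C)(C)C)C=C=C(C)C)C2=C1 | intermediate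
21 | 14,15-epoxy δ-lactone | O=C1O[C@@H](c5ccoc5)[C@]2(C)CC[C@H]([C@@H](C)O[Si](C)(C)C(C)(C)C)[C@@](C)([C@@H](O[Si](C)(C)C(C)(C)C)C=C=C(C)C)[C@]23O[C@H]13 | intermediate
22 | lithium hydroxy carboxylate (opened lactone) | [Li+].[O-]C(=O)[C@H]1O[C@@]12[C@](C)([C@@H](O)c1ccoc1)CC[C@H]([C@@H](C)O[Si](C)(C)C(C)(C)C)[C@@]2(C)[C@@H](O[Si](C)(C)C(C)(C)C)C=C=C(C)C | intermediate
23 | hydroxy methyl ester | COC(=O)[C@H]1O[C@@]12[C@](C)([C@@H](O)c1ccoc1)CC[C@H]([C@@H](C)O[Si](C)(C)C(C)(C)C)[C@@]2(C)[C@@H](O[Si](C)(C)C(C)(C)C)C=C=C(C)C | intermediate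
24 | keto ester (C17 ketone, C16 methyl ester, two TBS ethers) | COC(=O)[C@H]1O[C@@]12[C@](C)(C(=O)c1ccoc1)CC[C@H]([C@@H](C)O[Si](C)(C)C(C)(C)C)[C@@]2(C)[C@@H](O[Si](C)(C)C(C)(C)C)C=C=C(C)C | intermediate
25 | diol (C7 allenyl carbinol, C10 alcohol) | COC(=O)[C@H]1O[C@@]12[C@](C)(C(=O)c1ccoc1)CC[C@H]([C@@H](C)O)[C@@]2(C)[C@@H](O)C=C=C(C)C | intermediate
26 | allenyl ketone | COC(=O)[C@H]1O[C@@]12[C@](C)(C(=O)c1ccoc1)CC[C@H]([C@@H](C)O)[C@@]2(C)C(=O)C=C=C(C)C | intermediate
27 | (Z)-3-iodoacrylic acid | OC(=O)/C=C\I | starting material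
28 | σ-allylpalladium iodide (η1 form of the π-allyl, free acid) | COC(=O)[C@H]1O[C@@]12[C@](C)(C(=O)c1ccoc1)CC[C@H]([C@@H](C)O)[C@@]2(C)C(=O)/C=C(\C=C/C(=O)O)C(C)(C)[Pd]I | intermediate
29 | CNP0293135.1 | COC(=O)[C@H]1O[C@@]12[C@](C)(C(=O)c1ccoc1)CC[C@H]([C@@H](C)O)[C@@]2(C)C(=O)/C=C1\C=CC(=O)OC1(C)C | target

**Step count**

Total: 17 steps. Longest linear sequence: 16 steps (1–6 and 8–17); step 7 is a one-step side branch.

**Steps most likely to fail**

Step 17. The electrophilic allenone may be consumed by conjugate addition of the carboxylate or the ligand, or by base-induced isomerisation to a dienone, before carbopalladation; the carboxylate could also attack the acyl-bearing allyl terminus. Fallback: set out from diol 25 and run the same palladium annulation with 27 at the carbinol oxidation level, where the allene is no Michael acceptor and the neopentyl carbinol terminus sterically forces attack at CMe2. This should give the allylic alcohol lactone F1. MnO2 oxidation of the now allylic C7 carbinol then comes back to the route at 29.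

Step 13. Peroxide addition at the doubly neopentyl β-carbon C14 may not occur, or may take place on the wrong face or at the lactone carbonyl. Fallback: set out from 20 and change to an electrophilic, hydroxyl-directed epoxidation. DIBAL-H reduction should give the allylic diol F2. Sharpless epoxidation (Ti(OiPr)4, D-(−)-DET, TBHP; the tartrate is chosen by the mnemonic to deliver oxygen anti to the C13 methyl, which is also the less hindered face) should give the epoxy diol F3. Dess–Martin oxidation of both alcohols gives the keto aldehyde F4. Pinnick oxidation gives the keto acid F5, which is methylated at once with TMSCHN2. The route is rejoined at 24.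

Step 8. The aldol at the congested tetrasubstituted enolate may be slow or reverse before silylation, the enolate may add in conjugate fashion to the allenal, or facial selectivity may be poor. Fallback: set out from 10 and build the quaternary centre with the smallest electrophile. The lithium enolate and monomeric formaldehyde should give the hydroxymethyl ketone F6. Dess–Martin oxidation gives the neopentyl aldehyde F7. Addition of 1-lithio-3-methylbuta-1,2-diene 12 at −78 °C gives the allenyl carbinol F8 (either carbinol epimer serves). Silylation with TBSOTf and 2,6-lutidine comes back to the route at 16.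

**Further compounds**

F1 | step 17 | allylic alcohol lactone (C7 carbinol of the target) | COC(=O)[C@H]1O[C@@]12[C@](C)(C(=O)c1ccoc1)CC[C@H]([C@@H](C)O)[C@@]2(C)[C@@H](O)/C=C1\C=CC(=O)OC1(C)C
F2 | step 13 | allylic diol (C16 primary alcohol, C17 alcohol) | OC/C=C1\[C@](C)([C@@H](O)c2ccoc2)CC[C@H]([C@@H](C)O[Si](C)(C)C(C)(C)C)[C@@]1(C)[C@@H](O[Si](C)(C)C(C)(C)C)C=C=C(C)C
F3 | step 13 | 14,15-epoxy diol | OC[C@H]1O[C@@]12[C@](C)([C@@H](O)c1ccoc1)CC[C@H]([C@@H](C)O[Si](C)(C)C(C)(C)C)[C@@]2(C)[C@@H](O[Si](C)(C)C(C)(C)C)C=C=C(C)C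
F4 | step 13 | epoxy keto aldehyde | O=C[C@H]1O[C@@]12[C@](C)(C(=O)c1ccoc1)CC[C@H]([C@@H](C)O[Si](C)(C)C(C)(C)C)[C@@]2(C)[C@@H](O[Si](C)(C)C(C)(C)C)C=C=C(C)C
F5 | step 13 | epoxy keto acid | OC(=O)[C@H]1O[C@@]12[C@](C)(C(=O)c1ccoc1)CC[C@H]([C@@H](C)O[Si](C)(C)C(C)(C)C)[C@@]2(C)[C@@H](O[Si](C)(C)C(C)(C)C)C=C=C(C)C
F6 | step 8 | C8 hydroxymethyl ketone | O=C1[C@](C)([C@@H](O[Si](CC)(CC)CC)c2ccoc2)CC[C@H]([C@@H](C)O[Si](C)(C)C(C)(C)C)[C@@]1(C)CO
F7 | step 8 | C8 formyl ketone | O=C1[C@](C)([C@@H](O[Si](CC)(CC)CC)c2ccoc2)CC[C@H]([C@@H](C)O[Si](C)(C)C(C)(C)C)[C@@]1(C)C=O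
F8 | step 8 | C7 allenyl carbinol (free alcohol of 16) | O=C1[C@](C)([C@@H](O[Si](CC)(CC)CC)c2ccoc2)CC[C@H]([C@@H](C)O[Si](C)(C)C(C)(C)C)[C@@]1(C)[C@@H](O)C=C=C(C)C
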